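The numbers were chosen freely, and the outcome is calculated.

In a one-step world a species has a single clock. The bis adduct here has a pair: reagent turns it into triple product, and substrate turns it into side product.

| setting | dawn | noon | summer | winter |
|---|---|---|---|---|
| substrate | 0.10 M (fed, over 1.5 min) | 0.10 M | 0.10 M (in portions, 4, over 1.5 min) | 0.10 M |
| reagent | 0.130 M | 0.130 M | 0.130 M | 0.130 M (fed, over 1.5 min) |
| time | 4.0 min | 4.0 min | 4.0 min | 4.0 min |
| remark | all else is in the flask from the start; the feed brings no volume worth counting | everything together at the start | first portion at the start, last at 1.5 min | all else is in the flask from the start; the feed brings no volume worth counting |

- the best flask by share of bis adduct in bis adduct plus triple product; "all alike" if 1.5 percentage points covers them all (dawn / noon / summer / winter / all alike)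
- share of bis adduct in bis adduct plus triple product at the end, dawn
- share of bis adduct in bis adduct plus triple product at the end, noon
- share of bis adduct in bis adduct plus triple product at the end, summer
- share of bis adduct in bis adduct plus triple product at the end, winter

- in percentages every species weighs as the substrate in it: one side product counts as two
- two of one species on the left: rate k times its square, two consumed each time
- run time (dawn): 4.0 min

    substrate + reagent → single product + released group (k1 = 0.453 /M/s)
    reagent + single product → bis adduct + released group (k2 = 0.239 /M/s)
    reagent + bis adduct → triple product + released group (k3 = 0.538 /M/s)
    substrate + bis adduct → side product (k4 = 0.775 /M/s)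
    2 reagent → self-condensation product (k5 = 0.529 /M/s)

I carry one rate through the flasks. With the charges, substrate drains bis adduct at 4.65 /min, a half-life of 0.15 min, and reagent gives 0.17 min. Each is short against the run. While c(substrate) barely moves, the substrate drain is pseudo-first-order.

This drain falls in step with c(substrate). In winter I balance the reagent feed against its step with substrate. Reagent's loss to self-condensation then stands to that step as 0.745 to one. The drain therefore slows by the factor 0.255, the part of the substrate that this reagent leaves.

My carried quantity is the scavenging count, the e-foldings of bis adduct under substrate from the end of the dosing time to the reading. I make it 2.96 for winter, so I reckon that 5.17 % of the bis adduct at the end of the feed survives.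

In noon the start ratio is 3.04, higher than winter's, and over the same window the count becomes 7.88. In dawn and summer reagent by itself halves in 0.121 min, shorter than the dosing time. I therefore leave their drain unslowed, which gives a count of 11.6. So I expect winter to lead, since its count is lowest. The count gives a survival, though, and I do not take it as far as a share.

The forecast names winter, with 0.4 % for dawn, 4.3 % for noon, 0.2 % for summer and 26 % for winter: “So the end share depends on how much substrate is left.” The flasks give winter as best, with 0.414 % for dawn, 1.67 % for noon, 0.292 % for summer and 23.2 % for winter.

At 4.00 min in winter the substrate reads 23.1 % against my 25.5 %. Bis adduct in winter goes from 3.97 % at 1.50 min to 0.853 % at 4.00 min, so the later amount is 21.5 % of the earlier, where the count gave 5.17 %. The neighbouring flask is winter with 0.40 M of substrate. The same reckoning gives a ratio of 0.0465 and a count of 32.1. That flask ends with triple product at 0.0398 %, bis adduct at 0 % and a share of 0 %.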